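The target has one stereocentre, C3, bonded to the ring methylenes C2 and C4, one hydrogen and ring B carbon C1'. Cutting C3–C1' (with one C4–H) therefore removes all stereochemistry and leaves a flat 2H-chromene with a C3=C4 alkene.
Ring A of that chromene (ether O1, formyl on C8, oxygen on C7, methoxy on C5, hydrogen-bearing C4a) is symmetric 2,6-dihydroxy-4-methoxybenzaldehyde, so either hydroxyl can become O1 and only one ortho carbon is open for ring closure.
Further cuts: C4–C4a of the pyran ring (back to an aryl propargyl ether) and the prenyl–aryl bond of ring B (back to protected 4-bromoresorcinol).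
Forward order: ring A is bought complete, ring C is closed by 6-endo hydroarylation of the propargyl ether, and ring B is prenylated separately and joined last at C3.
Stereochemistry: 3R is set in the union by face-selective syn carbopalladation of the achiral chromene under Pd(OAc)2/MeO-MOP, followed by formate reduction of the C4–Pd bond; nothing later can epimerise C3.

Key step: step 6

Assumption: the sense of induction of the chiral ligand on this new substrate cannot be derived from precedent; the route is written for the MeO-MOP enantiomer that gives 3R, to be chosen by a pilot run.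

Step 1
Reactants: 1 2,6-dihydroxy-4-methoxybenzaldehyde; 2 propargyl bromide (3-bromoprop-1-yne)
Product: 3 2-hydroxy-4-methoxy-6-(prop-2-yn-1-yloxy)benzaldehyde
Conditions: 2 (1.05 equiv), K2CO3 (1.1 equiv), acetone, rt to 40 °C
Reagents that add atoms: none
Why: Williamson ether synthesis in which the two phenols of 1 are equivalent and, once one is alkylated, the other stays hydrogen-bonded to the formyl group and is much less nucleophilic, so one equivalent of bromide should stop at the mono-ether.

Step 2
Reactants: 3 2-hydroxy-4-methoxy-6-(prop-2-yn-1-yloxy)benzaldehyde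
Product: 4 4-methoxy-2-(methoxymethoxy)-6-(prop-2-yn-1-yloxy)benzaldehyde
Conditions: MOMCl, i-Pr2NEt, CH2Cl2, 0 °C to rt
Reagents that add atoms: chloromethyl methyl ether (MOMCl), COCCl
Why: MOM protection (O-alkylation of the salicylaldehyde-type phenol with a hindered amine base) masks the acidic, metal-chelating hydroxyl before the gold and palladium steps.

Step 3
Reactants: 4 4-methoxy-2-(methoxymethoxy)-6-(prop-2-yn-1-yloxy)benzaldehyde
Product: 5 5-methoxy-7-(methoxymethoxy)-2H-chromene-8-carbaldehyde
Conditions: Ph3PAuNTf2 (3 mol%), CH2Cl2, rt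
Reagents that add atoms: none
Why: Intramolecular alkyne hydroarylation in which monovalent gold activates the terminal alkyne and the only free ring carbon ortho to the ether oxygen (flanked by the methoxy group, para to the MOM ether) attacks the terminal alkyne carbon in a 6-endo-dig closure, giving the 2H-chromene after protodeauration.

Step 4
Reactants: 6 4-bromoresorcinol (4-bromobenzene-1,3-diol)
Product: 7 1-bromo-2,4-bis(methoxymethoxy)benzene
Conditions: MOMCl (2.4 equiv), i-Pr2NEt, CH2Cl2, 0 °C to rt
Reagents that add atoms: chloromethyl methyl ether (MOMCl), COCCl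
Why: Standard bis-MOM protection of both phenols, which also installs the two directing groups that flank the ring position to be metalated next.

Step 5
Reactants: 7 1-bromo-2,4-bis(methoxymethoxy)benzene; 8 prenyl bromide (1-bromo-3-methylbut-2-ene)
Product: 10 1-bromo-2,4-bis(methoxymethoxy)-3-(3-methylbut-2-en-1-yl)benzene, via aryllithium 9 (not isolated)
Conditions: LiTMP (from 2,2,6,6-tetramethylpiperidine and n-BuLi), THF, −78 °C; CuBr·SMe2 (20 mol%), then 8, −78 to 0 °C
Reagents that add atoms: none
Why: Directed ortho-metalation with a non-nucleophilic lithium amide removes the most acidic proton, the one between the two OMOM groups, without bromine–lithium exchange, and the aryllithium is then allylated at the primary carbon of prenyl bromide under copper catalysis, attack at the tertiary end being disfavoured by the two ortho substituents.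

Step 6
Reactants: 5 5-methoxy-7-(methoxymethoxy)-2H-chromene-8-carbaldehyde; 10 1-bromo-2,4-bis(methoxymethoxy)-3-(3-methylbut-2-en-1-yl)benzene
Product: 11 (3R)-3-[2,4-bis(methoxymethoxy)-3-(3-methylbut-2-en-1-yl)phenyl]-5-methoxy-7-(methoxymethoxy)chromane-8-carbaldehyde
Conditions: Pd(OAc)2 (5 mol%), MeO-MOP (12 mol%, whichever enantiomer leads to 3R), HCO2Na (2.5 equiv), n-Bu4NBr (1 equiv), 10 (1.3 equiv), DMF, 70 °C
Reagents that add atoms: none
Why: Proposed new method: bromide 10 adds oxidatively to zerovalent palladium carrying the chiral monophosphine, and the arylpalladium bromide inserts syn across the C3=C4 alkene of 5 with aryl going to C3 and palladium to benzylic C4; the hydrogen on C3 then lies on the face opposite to palladium and C4a has none, so syn β-hydride elimination has no partner and the alkylpalladium persists until bromide is exchanged for formate, CO2 is lost and the Pd–H reductively eliminates to the C4 methylene. The closest known reaction types are the palladium-mediated oxyarylation of 2H-chromenes with 2-halophenols (same regiochemistry, aryl to C3 and palladium to C4) and enantioselective reductive Heck hydroarylations of strained and other cyclic alkenes with formate. No ring is formed in this step, since rings A and C arrive intact in 5 and ring B in 10. The new C3 stereocentre is controlled only by the chiral ligand on palladium, which distinguishes the two faces of the planar, achiral chromene in the migratory insertion. The step needs regioselectivity for C3 arylation, which the π-benzyl stabilisation of palladium at C4 by the electron-rich ring A provides, with added bromide keeping palladium on the neutral, halide-bound pathway that disfavours C4 arylation. It also needs chemoselectivity, which follows from the cis-disubstituted styrenyl alkene being the only olefin that undergoes carbopalladation (the trisubstituted prenyl group is inert) and from the tolerance of the aryl aldehyde and MOM ethers for palladium and formate.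

Step 7
Reactants: 11 (3R)-3-[2,4-bis(methoxymethoxy)-3-(3-methylbut-2-en-1-yl)phenyl]-5-methoxy-7-(methoxymethoxy)chromane-8-carbaldehyde
Product: 12 (3R)-3-[2,4-dihydroxy-3-(3-methylbut-2-en-1-yl)phenyl]-7-hydroxy-5-methoxychromane-8-carbaldehyde (CNP0399843.1)
Conditions: HCl (1.25 M in MeOH), 0 °C to rt, short reaction time; aq NaHCO3 work-up
Reagents that add atoms: none
Why: Acid-catalysed acetal exchange with methanol cleaves all three MOM ethers (the one ortho to the formyl group fastest), and dilute, cold, brief acid should leave the prenyl group uncyclised although it is now flanked by two free phenols, while C3 has no pathway to epimerise.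

Compound list
1 | 2,6-dihydroxy-4-methoxybenzaldehyde | COc1cc(O)c(C=O)c(O)c1 | starting material
2 | propargyl bromide (3-bromoprop-1-yne) | C#CCBr | starting material
3 | 2-hydroxy-4-methoxy-6-(prop-2-yn-1-yloxy)benzaldehyde | COc1cc(O)c(C=O)c(OCC#C)c1 | intermediate
4 | 4-methoxy-2-(methoxymethoxy)-6-(prop-2-yn-1-yloxy)benzaldehyde | COc1cc(OCOC)c(C=O)c(OCC#C)c1 | intermediate
5 | 5-methoxy-7-(methoxymethoxy)-2H-chromene-8-carbaldehyde | COc1cc(OCOC)c(C=O)c2c1C=CCO2 | intermediate
6 | 4-bromoresorcinol (4-bromobenzene-1,3-diol) | Oc1ccc(Br)c(O)c1 | starting material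
7 | 1-bromo-2,4-bis(methoxymethoxy)benzene | COCOc1ccc(Br)c(OCOC)c1 | intermediate
8 | prenyl bromide (1-bromo-3-methylbut-2-ene) | CC(C)=CCBr | starting material
9 | [3-bromo-2,6-bis(methoxymethoxy)phenyl]lithium | COCOc1ccc(Br)c(OCOC)c1[Li] | intermediate (not isolated)
10 | 1-bromo-2,4-bis(methoxymethoxy)-3-(3-methylbut-2-en-1-yl)benzene | COCOc1ccc(Br)c(OCOC)c1CC=C(C)C | intermediate
11 | (3R)-3-[2,4-bis(methoxymethoxy)-3-(3-methylbut-2-en-1-yl)phenyl]-5-methoxy-7-(methoxymethoxy)chromane-8-carbaldehyde | COc1cc(OCOC)c(C=O)c2c1C[C@H](c1ccc(OCOC)c(CC=C(C)C)c1OCOC)CO2 | intermediate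
12 | (3R)-3-[2,4-dihydroxy-3-(3-methylbut-2-en-1-yl)phenyl]-7-hydroxy-5-methoxychromane-8-carbaldehyde | COc1cc(O)c(C=O)c2c1C[C@H](c1ccc(O)c(CC=C(C)C)c1O)CO2 | target

Total step count: 7. Longest linear sequence: 5 steps (steps 1, 2, 3, 6, 7); the ring B branch (steps 4, 5) joins at step 6.

Steps most likely to fail

Step 6 (asymmetric hydroarylation).
- What may go wrong: formate may reduce the arylpalladium bromide before it inserts, so that the aryl bromide is simply debrominated. Insertion into the cis-disubstituted, electron-rich alkene may be slow. The benzylic alkylpalladium may epimerise and eliminate to the achiral 3-aryl-2H-chromene. Facial selectivity may be poor.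
- Fallback, known chemistry only: it sets out from propargyl ether 4 and bromide 10 and comes back to the route at 11; the C3–C1' bond is made by Suzuki–Miyaura coupling and the stereocentre by asymmetric hydrogenation. Alkyne 4 would be iodinated at its terminus (NIS, AgNO3 as catalyst, acetone, rt) to 2-[(3-iodoprop-2-yn-1-yl)oxy]-4-methoxy-6-(methoxymethoxy)benzaldehyde F1. IPrAuNTf2 (IPr = 1,3-bis(2,6-diisopropylphenyl)imidazol-2-ylidene) in hot 1,4-dioxane should cycloisomerise F1 with 1,2-iodine migration, a known way to 3-iodo-2H-chromenes, to give 3-iodo-5-methoxy-7-(methoxymethoxy)-2H-chromene-8-carbaldehyde F2. Bromide 10 would be converted by Miyaura borylation (B2pin2, PdCl2(dppf), KOAc, dioxane, 80 °C) into 2-[2,4-bis(methoxymethoxy)-3-(3-methylbut-2-en-1-yl)phenyl]-4,4,5,5-tetramethyl-1,3,2-dioxaborolane F3. Coupling of F2 with F3 (Pd(PPh3)4, K2CO3, dioxane/water, 80 °C) should give 3-[2,4-bis(methoxymethoxy)-3-(3-methylbut-2-en-1-yl)phenyl]-5-methoxy-7-(methoxymethoxy)-2H-chromene-8-carbaldehyde F4. Iridium-catalysed asymmetric hydrogenation of the C3=C4 bond of F4, a reaction established for 3-aryl-2H-chromenes, would then give 11. The catalyst would be [Ir(cod)(tBu-PHOX)]BArF (cod = 1,5-cyclooctadiene, tBu-PHOX = 4-tert-butyl-2-[2-(diphenylphosphino)phenyl]-4,5-dihydrooxazole, BArF = tetrakis[3,5-bis(trifluoromethyl)phenyl]borate) in CH2Cl2 under H2, with the ligand antipode chosen for 3R. Hydrogen uptake would be stopped at one equivalent, because the non-conjugated, trialkyl-substituted prenyl alkene is expected to be reduced much more slowly by this catalyst class than the aryl-conjugated one.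

Step 5 (metalation and prenylation of the bromoarene).
- What may go wrong: deprotonation next to bromine may compete, leading to aryne formation or bromine migration. The hindered aryl metal may be allylated incompletely or at the tertiary end of prenyl bromide.
- Fallback: it sets out from prenyl bromide 8 and comes back to the route at 10; the order is reversed so that no strong base meets an aryl bromide. 1,3-Bis(methoxymethoxy)benzene F5 (commercial, or from resorcinol and MOMCl) would be lithiated with n-BuLi (THF, 0 °C) between its two OMOM groups to [2,6-bis(methoxymethoxy)phenyl]lithium F6. With CuBr·SMe2 and 8, F6 should give 1,3-bis(methoxymethoxy)-2-(3-methylbut-2-en-1-yl)benzene F7. Electrophilic bromination of F7 with NBS (MeCN, −20 °C) would then deliver 10; the ring position para to one OMOM group and ortho to the other is expected to react faster than the prenyl alkene in the absence of an added nucleophile.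

Step 7 (global deprotection).
- What may go wrong: a liberated ring B phenol may add to the protonated prenyl double bond (chroman formation) while the unchelated MOM ethers are still cleaving slowly.
- Fallback: it sets out from phenol 3 and 4-bromoresorcinol 6 and comes back to the route at target 12; the MOM groups are replaced by fluoride-labile SEM groups so that no acid is needed at the end. Phenol 3 with SEMCl (i-Pr2NEt, CH2Cl2) would give 4-methoxy-2-(prop-2-yn-1-yloxy)-6-{[2-(trimethylsilyl)ethoxy]methoxy}benzaldehyde F8. Cyclisation as in step 3 would give 5-methoxy-7-{[2-(trimethylsilyl)ethoxy]methoxy}-2H-chromene-8-carbaldehyde F9. Diol 6 with SEMCl would give 1-bromo-2,4-bis{[2-(trimethylsilyl)ethoxy]methoxy}benzene F10. Metalation as in step 5 would give (3-bromo-2,6-bis{[2-(trimethylsilyl)ethoxy]methoxy}phenyl)lithium F11, and prenylation with 8 would give 1-bromo-3-(3-methylbut-2-en-1-yl)-2,4-bis{[2-(trimethylsilyl)ethoxy]methoxy}benzene F12. Union of F9 and F12 under the conditions of step 6 would give (3R)-5-methoxy-3-[3-(3-methylbut-2-en-1-yl)-2,4-bis{[2-(trimethylsilyl)ethoxy]methoxy}phenyl]-7-{[2-(trimethylsilyl)ethoxy]methoxy}chromane-8-carbaldehyde F13. Tetrabutylammonium fluoride (DMPU, 50 °C, ethylenediamine as formaldehyde scavenger) should then remove all three SEM groups under basic conditions, in which phenoxides do not add to the prenyl alkene, giving 12.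

Further compounds
F1 | step 6 | 2-[(3-iodoprop-2-yn-1-yl)oxy]-4-methoxy-6-(methoxymethoxy)benzaldehyde | COc1cc(OCOC)c(C=O)c(OCC#CI)c1
F2 | step 6 | 3-iodo-5-methoxy-7-(methoxymethoxy)-2H-chromene-8-carbaldehyde | COc1cc(OCOC)c(C=O)c2c1C=C(I)CO2
F3 | step 6 | 2-[2,4-bis(methoxymethoxy)-3-(3-methylbut-2-en-1-yl)phenyl]-4,4,5,5-tetramethyl-1,3,2-dioxaborolane | COCOc1ccc(B2OC(C)(C)C(C)(C)O2)c(OCOC)c1CC=C(C)C
F4 | step 6 | 3-[2,4-bis(methoxymethoxy)-3-(3-methylbut-2-en-1-yl)phenyl]-5-methoxy-7-(methoxymethoxy)-2H-chromene-8-carbaldehyde | COc1cc(OCOC)c(C=O)c2c1C=C(c1ccc(OCOC)c(CC=C(C)C)c1OCOC)CO2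
F5 | step 5 | 1,3-bis(methoxymethoxy)benzene | COCOc1cccc(OCOC)c1
F6 | step 5 | [2,6-bis(methoxymethoxy)phenyl]lithium | COCOc1cccc(OCOC)c1[Li]
F7 | step 5 | 1,3-bis(methoxymethoxy)-2-(3-methylbut-2-en-1-yl)benzene | COCOc1cccc(OCOC)c1CC=C(C)C
F8 | step 7 | 4-methoxy-2-(prop-2-yn-1-yloxy)-6-{[2-(trimethylsilyl)ethoxy]methoxy}benzaldehyde | COc1cc(OCOCC[Si](C)(C)C)c(C=O)c(OCC#C)c1
F9 | step 7 | 5-methoxy-7-{[2-(trimethylsilyl)ethoxy]methoxy}-2H-chromene-8-carbaldehyde | COc1cc(OCOCC[Si](C)(C)C)c(C=O)c2c1C=CCO2
F10 | step 7 | 1-bromo-2,4-bis{[2-(trimethylsilyl)ethoxy]methoxy}benzene | C[Si](C)(C)CCOCOc1ccc(Br)c(OCOCC[Si](C)(C)C)c1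
F11 | step 7 | (3-bromo-2,6-bis{[2-(trimethylsilyl)ethoxy]methoxy}phenyl)lithium | C[Si](C)(C)CCOCOc1ccc(Br)c(OCOCC[Si](C)(C)C)c1[Li]
F12 | step 7 | 1-bromo-3-(3-methylbut-2-en-1-yl)-2,4-bis{[2-(trimethylsilyl)ethoxy]methoxy}benzene | C[Si](C)(C)CCOCOc1ccc(Br)c(OCOCC[Si](C)(C)C)c1CC=C(C)C
F13 | step 7 | (3R)-5-methoxy-3-[3-(3-methylbut-2-en-1-yl)-2,4-bis{[2-(trimethylsilyl)ethoxy]methoxy}phenyl]-7-{[2-(trimethylsilyl)ethoxy]methoxy}chromane-8-carbaldehyde | COc1cc(OCOCC[Si](C)(C)C)c(C=O)c2c1C[C@H](c1ccc(OCOCC[Si](C)(C)C)c(CC=C(C)C)c1OCOCC[Si](C)(C)C)CO2
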